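**Plan** (germacrane numbering: lactone O–C6, C7, C8–O-angelate, C9H2, C10(C14)=C1, C2=O, C3=C4(C15), C5–OH, C11(=C13)–C12=O)
- Retrosynthetic cuts, in order: the C8–O ester and C11=C13; the C3=C4 olefin, traced back through an SO2 bridge to an eleven-membered cyclic sulfone; S–C3; C2–C3; C8–C9; C6–C7 with the lactone C–O; C4–S.
- Enabling feature: in the ten-membered carbocycle C1–C10, C3 and C4 form a trisubstituted Z-olefin between the C2 carbonyl and the C5 carbinol. Sulfur can therefore be placed on C4 by epoxide opening and joined to C3 by alkylation with an α-chloro ketone, then expelled as SO2.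
- Forward order: C4–C6 thio-diol → Evans aldol/lactonization (C6–C7, γ-lactone) → vinylogous Mukaiyama aldol (C8–C9, E-C10=C1) → C3 by chloromethylation → thiolate macrocyclization to the eleven-membered thiacycle → sulfone, dioxolane → ring contraction to the ten-membered ring → α-methylenation, angelate, unmasking.
- Stereochemistry: C5 from L-(+)-tartrate (Sharpless); C6 and C7 from (S)-4-benzyloxazolidinone (syn aldol, hence trans lactone); C8 by Felkin addition; E-C1=C10 from the s-trans dienol ether; Z-C3=C4 from the cis-episulfone.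

Key step: step 16

**Step 1**
Reactants: 1 (E)-but-2-en-1-ol
Product: 3 (2S,3R)-3-(tritylsulfanyl)butane-1,2-diol, via epoxy alcohol 2 (not isolated)
Conditions: Ti(OiPr)4 (cat.), L-(+)-diethyl tartrate, t-BuOOH, 4 Å MS, CH2Cl2, −20 °C; Me2S; then Ph3CSH, Ti(OiPr)4 (1.5 equiv), rt
Reagents that add atoms: tert-butyl hydroperoxide CC(C)(C)OO; triphenylmethanethiol SC(c1ccccc1)(c1ccccc1)c1ccccc1
Why: Sharpless asymmetric epoxidation with L-(+)-tartrate should set the future C5 (and C4) as the (2S,3S)-epoxy alcohol, and the Ti(OiPr)4-mediated opening by the thiol should occur at the carbon remote from the CH2OH group (future C4) with inversion, leaving the C5 carbinol untouched.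

**Step 2**
Reactants: 3 (2S,3R)-3-(tritylsulfanyl)butane-1,2-diol
Product: 5 (2S,3R)-1-(triethylsilyloxy)-2-(triisopropylsilyloxy)-3-(tritylsulfanyl)butane, via primary triethylsilyl ether 4 (not isolated)
Conditions: Et3SiCl, imidazole, CH2Cl2, −40 °C; then iPr3SiOTf, 2,6-lutidine, −40 → 0 °C
Reagents that add atoms: chlorotriethylsilane CC[Si](Cl)(CC)CC; triisopropylsilyl triflate CC(C)[Si](OS(=O)(=O)C(F)(F)F)(C(C)C)C(C)C
Why: Sequential silylation should differentiate the hydroxyls on steric grounds, the silyl chloride taking the primary and the more reactive triflate the hindered secondary (future C5) oxygen.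

**Step 3**
Reactants: 5 bis-silyl ether
Product: 6 (2S,3R)-2-(triisopropylsilyloxy)-3-(tritylsulfanyl)butanal
Conditions: (COCl)2, DMSO, CH2Cl2, −78 → −30 °C; Et3N, −78 → 0 °C
Reagents that add atoms: none
Why: Under Swern conditions a primary triethylsilyl ether is cleaved and oxidized directly to the aldehyde while the secondary triisopropylsilyl ether stays inert, and the cold amine work-up should not epimerize the α-silyloxy centre.

**Step 4**
Reactants: 7 (S)-4-benzyl-1,3-oxazolidin-2-one; 8 methyl 4-chloro-4-oxobutanoate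
Product: 9 methyl 4-[(4S)-4-benzyl-2-oxo-1,3-oxazolidin-3-yl]-4-oxobutanoate
Conditions: Et3N, DMAP (cat.), CH2Cl2, 0 °C → rt
Reagents that add atoms: none
Why: DMAP-catalysed N-acylation of the oxazolidinone by the acid chloride is a standard way to make the succinate imide.

**Step 5**
Reactants: 9 succinate imide; 6 aldehyde
Product: 12 trans-γ-lactone imide (4S)-4-benzyl-3-{[(2S,3S)-5-oxo-2-[(1S,2R)-1-(triisopropylsilyloxy)-2-(tritylsulfanyl)propyl]oxolan-3-yl]carbonyl}-1,3-oxazolidin-2-one, via (Z)-boron enolate 10 (not isolated), via syn-aldol adduct 11 (not isolated)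
Conditions: Bu2BOTf, iPr2NEt, CH2Cl2, −78 → 0 °C; 6, −78 → 0 °C; MeOH/pH 7 buffer (no peroxide); then PPTS (cat.), toluene, 50 °C
Reagents that add atoms: none
Why: The Evans syn aldol (Zimmerman–Traxler transition state of the Z-boron enolate, facial control by the (S)-benzyl auxiliary, matched with the Felkin preference of the α-silyloxy aldehyde) should set C6 and C7, and 5-exo-trig lactonization of the C6 hydroxyl onto the methyl ester then gives the trans-lactone.

**Step 6**
Reactants: 12 lactone imide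
Product: 13 S-ethyl (2S,3S)-5-oxo-2-[(1S,2R)-1-(triisopropylsilyloxy)-2-(tritylsulfanyl)propyl]oxolane-3-carbothioate
Conditions: NaSEt, THF, 0 °C; NH4Cl (aq)
Reagents that add atoms: sodium ethanethiolate [Na+].[S-]CC
Why: Thiolate attacks the exocyclic imide carbonyl selectively (transthioesterification of N-acyl oxazolidinones) and is too weakly basic to epimerize C7 or to open the lactone irreversibly.

**Step 7**
Reactants: 13 thioester
Product: 14 (2S,3S)-5-oxo-2-[(1S,2R)-1-(triisopropylsilyloxy)-2-(tritylsulfanyl)propyl]oxolane-3-carbaldehyde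
Conditions: Et3SiH, 10% Pd/C, acetone, rt
Reagents that add atoms: none
Why: The Fukuyama reduction should convert the thioester to the aldehyde at the correct oxidation level under neutral conditions that leave the lactone and the base-sensitive β-acyloxy aldehyde intact.

**Step 8**
Reactants: 15 3-methylbut-2-enal
Product: 16 (E)-tert-butyldimethyl[(3-methylbuta-1,3-dien-1-yl)oxy]silane
Conditions: t-BuMe2SiOTf, Et3N, Et2O, 0 °C → rt
Reagents that add atoms: tert-butyldimethylsilyl triflate CC(C)(C)[Si](C)(C)OS(=O)(=O)C(F)(F)F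
Why: O-silylation of the enal followed by γ-deprotonation (soft enolization) is the usual route to the (E)-1-silyloxy diene.

**Step 9**
Reactants: 14 lactone aldehyde; 16 silyl dienol ether
Product: 17 δ-hydroxy enal: the γ-lactone of 14 bearing at C7 the (1S,3E)-1-hydroxy-3-methyl-5-oxopent-3-en-1-yl chain (C8–C9–C10(C14)=C1–C2HO)
Conditions: BF3·OEt2, CH2Cl2/Et2O, −78 °C; NaHCO3 (aq)
Reagents that add atoms: none
Why: In this vinylogous Mukaiyama aldol the diene terminus (γ-carbon) attacks the BF3-activated aldehyde through an open transition state anti to the larger C6 ring carbon (Felkin), which should place the C8 hydroxyl syn to C11, and the s-trans diene should give the E-C10=C1 enal.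

**Step 10**
Reactants: 17 δ-hydroxy enal
Product: 18 C8 tert-butyldimethylsilyl ether of 17
Conditions: t-BuMe2SiOTf, 2,6-lutidine, CH2Cl2, −78 °C
Reagents that add atoms: tert-butyldimethylsilyl triflate CC(C)(C)[Si](C)(C)OS(=O)(=O)C(F)(F)F
Why: Standard silylation blocks the C8 hydroxyl, which could otherwise translactonize onto C12, with a group that can later be removed in the presence of the triisopropylsilyl ether.

**Step 11**
Reactants: 18 silyl-protected enal
Product: 19 allylic chlorohydrin (C2 carbinol, both epimers; C3 = CH2Cl)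
Conditions: ICH2Cl, MeLi·LiBr, THF, −78 °C; AcOH, −78 °C
Reagents that add atoms: chloroiodomethane ClCI
Why: Chloromethyllithium generated in the presence of the substrate adds 1,2 to the aldehyde much faster than to the lactone at −78 °C, and the cold acidic quench should keep the chlorohydrin from closing to the epoxide; the new C2 centre is removed in the next step.

**Step 12**
Reactants: 19 chlorohydrin
Product: 20 α-chloro enone (C2 ketone, C3H2Cl, E-C10=C1)
Conditions: Dess–Martin periodinane, NaHCO3, CH2Cl2, 0 °C → rt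
Reagents that add atoms: none
Why: Buffered Dess–Martin oxidation of the allylic alcohol should give the enone without touching the trityl sulfide or the silyl ethers, and it merges both C2 epimers.

**Step 13**
Reactants: 20 α-chloro enone
Product: 22 eleven-membered β-keto sulfide (ring: S, C3, C2, C1, C10, C9, C8, C7, C6, C5, C4; trans-fused γ-lactone), via free thiol 21 (not isolated)
Conditions: CF3CO2H (5 vol%), Et3SiH, CH2Cl2, 0 °C; evaporate; then slow addition to Cs2CO3, DMF (1 mM), rt
Reagents that add atoms: none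
Why: Acidolysis of the S-trityl group with silane trapping of the trityl cation frees the C4 thiol, and the cesium thiolate should displace the α-keto chloride (a very fast SN2 reaction) under high dilution to close the thiacycle.

**Step 14**
Reactants: 22 macrocyclic β-keto sulfide
Product: 23 macrocyclic β-keto sulfone
Conditions: mCPBA (2.2 equiv), NaHCO3, CH2Cl2, 0 °C → rt
Reagents that add atoms: 3-chloroperoxybenzoic acid OOC(=O)c1cccc(Cl)c1
Why: Peracid oxidation of sulfide to sulfone is far faster than epoxidation of the electron-poor enone olefin, which is the only C=C present.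

**Step 15**
Reactants: 23 β-keto sulfone
Product: 24 C2 ethylene ketal (spiro-1,3-dioxolane) of 23
Conditions: Me3SiOCH2CH2OSiMe3, Me3SiOTf (cat.), CH2Cl2, −78 → −20 °C
Reagents that add atoms: 1,2-bis(trimethylsilyloxy)ethane C[Si](C)(C)OCCO[Si](C)(C)C
Why: Noyori ketalization masks the C2 ketone under kinetic, aprotic conditions that should not move the C10=C1 double bond; the ketal removes the extra acidity at C3 and makes C2 a quaternary, non-stereogenic centre for the next step.

**Step 16**
Reactants: 24 eleven-membered ketal sulfone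
Product: 29 ten-membered (1(10)E,3Z)-diene lactone with C2 dioxolane, C5 triisopropylsilyl ether and C8 tert-butyldimethylsilyl ether, via potassium seco-carboxylate 25 (not isolated), via C3-bromo sulfone 26 (not isolated), via episulfone 27 (not isolated), via hydroxy acid 28 (not isolated)
Conditions: KOH, t-BuOH/H2O, rt; CBr2F2, KOH/Al2O3, t-BuOH/CH2Cl2, 0 °C → rt; KH2PO4 (aq) to pH 5–6; then EDC·HCl, CH2Cl2, rt
Reagents that add atoms: none
Why: Hydroxide first opens the lactone to the carboxylate, which shields C11 from enolization; an α-sulfonyl carbanion is then brominated by CBr2F2, the carbanion on the other α-carbon displaces bromide in a 1,3-elimination to a thiirane 1,1-dioxide, and cheletropic loss of SO2 joins C3 to C4 as an olefin, so the eleven-membered thiacycle contracts to the ten-membered carbocycle. The closest known reaction type is the halogenative (Meyers/Chan) Ramberg–Bäcklund contraction of medium and large cyclic sulfones. The episulfone closes 3-exo-tet, the carbocycle arises by extrusion, not by a closure of its own, and EDC re-closes the γ-lactone 5-exo-trig at the only free hydroxyl (C6). No stereocentre is created; the Z geometry should follow from the kinetically preferred cis-fused episulfone under hydroxide conditions and from the lower strain of a Z olefin beside the E-C10=C1 bond. The step needs α-sulfonyl deprotonation without β-elimination and without halogenation elsewhere; this is secured by the quaternary C2 ketal (no enolizable or bis-allylic hydrogen, ring-opening of the tethered ketal oxygen is reversible), the poor leaving ability and low migratory aptitude of the C5 triisopropylsilyloxy group, and the carboxylate form of C12.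

**Step 17**
Reactants: 29 ring-contracted lactone
Product: 32 α-methylene lactone (C11=C13), via Mannich base 30 (not isolated), via methiodide 31 (not isolated)
Conditions: LiN(iPr)2, THF, −78 °C; CH2=NMe2+ I−, −78 °C → rt; then MeI, MeOH, rt; then NaHCO3 (aq)/EtOAc, rt
Reagents that add atoms: Eschenmoser's salt C=[N+](C)C.[I-]
Why: The lactone enolate is the only enolizable site, its Mannich reaction with the iminium salt followed by N-methylation and E1cB loss of trimethylamine is the classical α-methylenation of γ-lactones, and C11 becomes sp2 so no stereocentre is at stake.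

**Step 18**
Reactants: 32 α-methylene lactone
Product: 33 C8 alcohol (C5 triisopropylsilyl ether and C2 dioxolane retained)
Conditions: HF·pyridine, pyridine, THF, 0 °C → rt
Reagents that add atoms: none
Why: Buffered HF·pyridine should cleave the secondary tert-butyldimethylsilyl ether well before the bulkier triisopropylsilyl ether, and the anhydrous buffered medium should spare the dioxolane.

**Step 19**
Reactants: 33 C8 alcohol; 34 angelic acid ((Z)-2-methylbut-2-enoic acid)
Product: 36 C8 angelate, via mixed anhydride 35 (not isolated)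
Conditions: 34, 2,4,6-Cl3C6H2COCl, Et3N, toluene, rt; then 33, toluene, 75 °C
Reagents that add atoms: none
Why: Acylation through the 2,4,6-trichlorobenzoyl mixed anhydride without a nucleophilic catalyst (Yamaguchi-type esterification) is the established way to esterify hindered secondary alcohols with angelic acid without Z → E isomerization to the tiglate.

**Step 20**
Reactants: 36 protected angelate
Product: 37 target (5R,6S,7R,8S; 1(10)E,3Z)
Conditions: HF (48% aq), MeCN, 0 °C → rt
Reagents that add atoms: water O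
Why: Aqueous HF should remove the triisopropylsilyl ether and hydrolyse the acid-labile bis-allylic dioxolane in one operation, revealing the C5 alcohol and the cross-conjugated C2 dienone under conditions that the angelate and the α-methylene lactone tolerate.

**Compound list**
1 | (E)-but-2-en-1-ol | C/C=C/CO | starting material
2 | [(2S,3S)-3-methyloxiran-2-yl]methanol | C[C@@H]1O[C@H]1CO | intermediate
3 | (2S,3R)-3-(tritylsulfanyl)butane-1,2-diol | C[C@@H](SC(c1ccccc1)(c1ccccc1)c1ccccc1)[C@@H](O)CO | intermediate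
4 | (2S,3R)-1-(triethylsilyloxy)-3-(tritylsulfanyl)butan-2-ol | C[C@@H](SC(c1ccccc1)(c1ccccc1)c1ccccc1)[C@@H](O)CO[Si](CC)(CC)CC | intermediate
5 | (2S,3R)-1-(triethylsilyloxy)-2-(triisopropylsilyloxy)-3-(tritylsulfanyl)butane | C[C@@H](SC(c1ccccc1)(c1ccccc1)c1ccccc1)[C@@H](O[Si](C(C)C)(C(C)C)C(C)C)CO[Si](CC)(CC)CC | intermediate
6 | (2S,3R)-2-(triisopropylsilyloxy)-3-(tritylsulfanyl)butanal | C[C@@H](SC(c1ccccc1)(c1ccccc1)c1ccccc1)[C@@H](O[Si](C(C)C)(C(C)C)C(C)C)C=O | intermediate
7 | (S)-4-benzyl-1,3-oxazolidin-2-one | O=C1OC[C@H](Cc2ccccc2)N1 | starting material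
8 | methyl 4-chloro-4-oxobutanoate | COC(=O)CCC(=O)Cl | starting material
9 | methyl 4-[(4S)-4-benzyl-2-oxo-1,3-oxazolidin-3-yl]-4-oxobutanoate | COC(=O)CCC(=O)N1[C@@H](Cc2ccccc2)COC1=O | intermediate
10 | (Z)-dibutylboron enolate of 9 | COC(=O)C/C=C(\OB(CCCC)CCCC)N1[C@@H](Cc2ccccc2)COC1=O | intermediate
11 | open-chain syn-aldol adduct (C6 hydroxyl, methyl ester) | COC(=O)C[C@@H]([C@H](O)[C@H](O[Si](C(C)C)(C(C)C)C(C)C)[C@@H](C)SC(c1ccccc1)(c1ccccc1)c1ccccc1)C(=O)N1[C@@H](Cc2ccccc2)COC1=O | intermediate
12 | trans-γ-lactone imide | O=C1O[C@H]([C@H](O[Si](C(C)C)(C(C)C)C(C)C)[C@@H](C)SC(c2ccccc2)(c2ccccc2)c2ccccc2)[C@@H](C(=O)N2[C@@H](Cc3ccccc3)COC2=O)C1 | intermediate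
13 | S-ethyl (2S,3S)-5-oxo-2-[(1S,2R)-1-(triisopropylsilyloxy)-2-(tritylsulfanyl)propyl]oxolane-3-carbothioate | O=C1O[C@H]([C@H](O[Si](C(C)C)(C(C)C)C(C)C)[C@@H](C)SC(c2ccccc2)(c2ccccc2)c2ccccc2)[C@@H](C(=O)SCC)C1 | intermediate
14 | (2S,3S)-5-oxo-2-[(1S,2R)-1-(triisopropylsilyloxy)-2-(tritylsulfanyl)propyl]oxolane-3-carbaldehyde | O=C1O[C@H]([C@H](O[Si](C(C)C)(C(C)C)C(C)C)[C@@H](C)SC(c2ccccc2)(c2ccccc2)c2ccccc2)[C@@H](C=O)C1 | intermediate
15 | 3-methylbut-2-enal | CC(C)=CC=O | starting material
16 | (E)-tert-butyldimethyl[(3-methylbuta-1,3-dien-1-yl)oxy]silane | C=C(C)/C=C/O[Si](C)(C)C(C)(C)C | intermediate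
17 | lactone δ-hydroxy enal (C8 hydroxyl, E-C10=C1, C2 aldehyde) | O=C1O[C@H]([C@H](O[Si](C(C)C)(C(C)C)C(C)C)[C@@H](C)SC(c2ccccc2)(c2ccccc2)c2ccccc2)[C@@H]([C@@H](O)C/C(C)=C/C=O)C1 | intermediate
18 | C8 tert-butyldimethylsilyl ether of 17 | O=C1O[C@H]([C@H](O[Si](C(C)C)(C(C)C)C(C)C)[C@@H](C)SC(c2ccccc2)(c2ccccc2)c2ccccc2)[C@@H]([C@@H](O[Si](C)(C)C(C)(C)C)C/C(C)=C/C=O)C1 | intermediate
19 | allylic chlorohydrin (both C2 epimers) | O=C1O[C@H]([C@H](O[Si](C(C)C)(C(C)C)C(C)C)[C@@H](C)SC(c2ccccc2)(c2ccccc2)c2ccccc2)[C@@H]([C@@H](O[Si](C)(C)C(C)(C)C)C/C(C)=C/C(O)CCl)C1 | intermediate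
20 | α-chloro enone | O=C1O[C@H]([C@H](O[Si](C(C)C)(C(C)C)C(C)C)[C@@H](C)SC(c2ccccc2)(c2ccccc2)c2ccccc2)[C@@H]([C@@H](O[Si](C)(C)C(C)(C)C)C/C(C)=C/C(=O)CCl)C1 | intermediate
21 | free C4 thiol of 20 | O=C1O[C@H]([C@H](O[Si](C(C)C)(C(C)C)C(C)C)[C@@H](C)S)[C@@H]([C@@H](O[Si](C)(C)C(C)(C)C)C/C(C)=C/C(=O)CCl)C1 | intermediate
22 | eleven-membered β-keto sulfide (4R; C5–C8 as in 37) | O=C1O[C@H]2[C@H](C1)[C@@H](O[Si](C)(C)C(C)(C)C)C/C(C)=C/C(=O)CS[C@H](C)[C@H]2O[Si](C(C)C)(C(C)C)C(C)C | intermediate
23 | eleven-membered β-keto sulfone | O=C1O[C@H]2[C@H](C1)[C@@H](O[Si](C)(C)C(C)(C)C)C/C(C)=C/C(=O)CS(=O)(=O)[C@H](C)[C@H]2O[Si](C(C)C)(C(C)C)C(C)C | intermediate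
24 | eleven-membered sulfone, C2 spiro-dioxolane | O=C1O[C@H]2[C@H](C1)[C@@H](O[Si](C)(C)C(C)(C)C)C/C(C)=C/C3(OCCO3)CS(=O)(=O)[C@H](C)[C@H]2O[Si](C(C)C)(C(C)C)C(C)C | intermediate
25 | potassium seco-carboxylate of 24 (C6 hydroxyl free) | O[C@H]1[C@H](CC(=O)[O-])[C@@H](O[Si](C)(C)C(C)(C)C)C/C(C)=C/C2(OCCO2)CS(=O)(=O)[C@H](C)[C@H]1O[Si](C(C)C)(C(C)C)C(C)C.[K+] | intermediate
26 | C3-bromo sulfone (C3 configuration unspecified) | O[C@H]1[C@H](CC(=O)[O-])[C@@H](O[Si](C)(C)C(C)(C)C)C/C(C)=C/C2(OCCO2)C(Br)S(=O)(=O)[C@H](C)[C@H]1O[Si](C(C)C)(C(C)C)C(C)C.[K+] | intermediate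
27 | cis-fused thiirane 1,1-dioxide across C3–C4 (facial sense unspecified) | O[C@H]1[C@H](CC(=O)[O-])[C@@H](O[Si](C)(C)C(C)(C)C)C/C(C)=C/C2(OCCO2)C3C(C)(S3(=O)=O)[C@H]1O[Si](C(C)C)(C(C)C)C(C)C.[K+] | intermediate
28 | ring-contracted (1(10)E,3Z)-diene hydroxy acid | O[C@H]1[C@H](CC(=O)O)[C@@H](O[Si](C)(C)C(C)(C)C)C/C(C)=C/C2(OCCO2)/C=C(/C)[C@H]1O[Si](C(C)C)(C(C)C)C(C)C | intermediate
29 | ten-membered (1(10)E,3Z)-diene lactone, C2 dioxolane | O=C1O[C@H]2[C@H](C1)[C@@H](O[Si](C)(C)C(C)(C)C)C/C(C)=C/C3(OCCO3)/C=C(/C)[C@H]2O[Si](C(C)C)(C(C)C)C(C)C | intermediate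
30 | C11 dimethylaminomethyl lactone (C11 configuration unspecified) | CN(C)CC1C(=O)O[C@H]2[C@H]1[C@@H](O[Si](C)(C)C(C)(C)C)C/C(C)=C/C3(OCCO3)/C=C(/C)[C@H]2O[Si](C(C)C)(C(C)C)C(C)C | intermediate
31 | trimethylammonium iodide of 30 | C[N+](C)(C)CC1C(=O)O[C@H]2[C@H]1[C@@H](O[Si](C)(C)C(C)(C)C)C/C(C)=C/C3(OCCO3)/C=C(/C)[C@H]2O[Si](C(C)C)(C(C)C)C(C)C.[I-] | intermediate
32 | α-methylene lactone, fully protected | C=C1C(=O)O[C@H]2[C@H]1[C@@H](O[Si](C)(C)C(C)(C)C)C/C(C)=C/C3(OCCO3)/C=C(/C)[C@H]2O[Si](C(C)C)(C(C)C)C(C)C | intermediate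
33 | C8 alcohol | C=C1C(=O)O[C@H]2[C@H]1[C@@H](O)C/C(C)=C/C3(OCCO3)/C=C(/C)[C@H]2O[Si](C(C)C)(C(C)C)C(C)C | intermediate
34 | angelic acid, (Z)-2-methylbut-2-enoic acid | C/C=C(/C)C(=O)O | starting material
35 | (Z)-2-methylbut-2-enoic 2,4,6-trichlorobenzoic anhydride | C/C=C(/C)C(=O)OC(=O)c1c(Cl)cc(Cl)cc1Cl | intermediate
36 | C8 angelate, C5 triisopropylsilyl ether, C2 dioxolane | C=C1C(=O)O[C@H]2[C@H]1[C@@H](OC(=O)/C(C)=C\C)C/C(C)=C/C3(OCCO3)/C=C(/C)[C@H]2O[Si](C(C)C)(C(C)C)C(C)C | intermediate
37 | target, CNP0230565.9 | C=C1C(=O)O[C@H]2[C@H]1[C@@H](OC(=O)/C(C)=C\C)C/C(C)=C/C(=O)/C=C(/C)[C@H]2O | target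

**Totals**
Total step count: 20. Longest linear sequence: 18 steps (steps 1–3, 5–7, 9–20).

**Steps most likely to fail**

Step 16 (ring contraction). The α-sulfonyl carbanions may instead eliminate the C5 silyloxy group or open the ketal. The base may halogenate other sites or let silicon migrate to the liberated C6 alkoxide. The episulfone may also collapse with loss of Z selectivity. The fallback sets out from 23 and places the halogen before any base is used: chlorination of the activated C3 methylene with SO2Cl2 in CH2Cl2 at 0 °C should give the α-chloro-β-keto sulfone F1. Ketalization as in step 15 would give the chloro ketal sulfone F2. Treatment with KOtBu in THF at −78 → 0 °C (classical Ramberg–Bäcklund of a preformed α-chloro sulfone, lactone left closed) returns to the route at 29.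

Step 9 (vinylogous aldol). Facial selectivity at C8 may be poor, the enal may form as an E/Z mixture, and the β-acyloxy aldehyde may eliminate. The fallback sets out from 14 and uses reagent control: (−)-B-methallyldiisopinocampheylborane (from (−)-Ipc2BOMe and methallylmagnesium chloride, Et2O, −78 °C, ethanolamine work-up) should give the homoallylic alcohol F3. Silylation (t-BuMe2SiOTf, 2,6-lutidine) gives the silyl ether F4. Cross-metathesis of its 1,1-disubstituted olefin with (E)-but-2-enal (second-generation Hoveyda–Grubbs catalyst, CH2Cl2, 40 °C) returns to the route at 18.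

Step 13 (macrocyclization). Oligomerization may outrun closure of the eleven-membered ring, and the base may degrade the α-chloro enone or promote thiolate conjugate addition. The fallback sets out from 19, before the oxidation: detritylation (CF3CO2H, Et3SiH) gives the mercapto chlorohydrin F5. Cs2CO3 in dilute DMF should close the ring by thiolate attack on the primary chloride, or on the vinyl epoxide formed from it in the flask, to give the macrocyclic β-hydroxy sulfide F6. Oxidation of both sulfur and the carbinol with Pr4N[RuO4] (cat.) and N-methylmorpholine N-oxide returns to the route at 23.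

**Further compounds**
F1 | step 16 | C3-chloro β-keto sulfone (C3 configuration unspecified) | O=C1O[C@H]2[C@H](C1)[C@@H](O[Si](C)(C)C(C)(C)C)C/C(C)=C/C(=O)C(Cl)S(=O)(=O)[C@H](C)[C@H]2O[Si](C(C)C)(C(C)C)C(C)C
F2 | step 16 | C3-chloro sulfone, C2 dioxolane | O=C1O[C@H]2[C@H](C1)[C@@H](O[Si](C)(C)C(C)(C)C)C/C(C)=C/C3(OCCO3)C(Cl)S(=O)(=O)[C@H](C)[C@H]2O[Si](C(C)C)(C(C)C)C(C)C
F3 | step 9 | lactone homoallylic alcohol (C8 hydroxyl, 2-methylallyl chain) | O=C1O[C@H]([C@H](O[Si](C(C)C)(C(C)C)C(C)C)[C@@H](C)SC(c2ccccc2)(c2ccccc2)c2ccccc2)[C@@H]([C@@H](O)CC(C)=C)C1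
F4 | step 9 | C8 tert-butyldimethylsilyl ether of F3 | O=C1O[C@H]([C@H](O[Si](C(C)C)(C(C)C)C(C)C)[C@@H](C)SC(c2ccccc2)(c2ccccc2)c2ccccc2)[C@@H]([C@@H](O[Si](C)(C)C(C)(C)C)CC(C)=C)C1
F5 | step 13 | mercapto chlorohydrin (both C2 epimers) | O=C1O[C@H]([C@H](O[Si](C(C)C)(C(C)C)C(C)C)[C@@H](C)S)[C@@H]([C@@H](O[Si](C)(C)C(C)(C)C)C/C(C)=C/C(O)CCl)C1
F6 | step 13 | eleven-membered β-hydroxy sulfide (both C2 epimers) | O=C1O[C@H]2[C@H](C1)[C@@H](O[Si](C)(C)C(C)(C)C)C/C(C)=C/C(O)CS[C@H](C)[C@H]2O[Si](C(C)C)(C(C)C)C(C)C
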